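If target and starting material are read in the same sample, divide one by the other before plotting either.

all flasks: starting material 0.40 M
- west: partner 1.5 equiv; protic impurity 0.40 M; catalyst 0.1 mol%; the very flask that is asked about, followed so far
- north-east: partner 1.5 equiv; protic impurity 0.40 M; catalyst 0.15 mol%; run made earlier
- flask: partner 1.50 equiv; protic impurity 0.400 M; catalyst 0.1 mol%; time 12 h

- west (time / h: target / %, starting material / %): 0.100: 19.2, 55.5; 0.200: 28.0, 35.2; 0.500: 29.1, 15.7; 1.00: 23.4, 8.8; 2.00: 13.9, 5.1; 5.00: 4.3, 1.7
- north-east (time / h: target / %, starting material / %): 0.100: 19.2, 55.6; 0.200: 27.4, 35.2; 0.500: 28.9, 15.8; 1.00: 22.1, 8.9; 2.00: 11.9, 4.2; 5.00: 4.4, 1.4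

(scatter of a reading: 0.5 percentage points)

- time up to 12 h at which target stands highest
- the amount of target, in percent of the starting material charged, at that time



Begin with the bench rule for low conversion: yield equals selectivity times conversion. In the west flask, the one asked about, the first reading gives a selectivity of 0.431 of the consumed fraction, and the second gives 0.432, so the rule holds that far. At 0.500 h it asks for 0.364 of the charge, but the west flask reads 29.1%, so the rule has stopped working.

Now take the ratio of target to starting material in the west flask. It reads 0.346 at 0.100 h and 1.85 at 0.500 h, then stands level at 2.66, 2.73 and 2.53. Call the pooled late value, summed target over summed starting material from 1.00 h on, the hold ratio: 2.67.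

Set the two lines equal. They cross at a starting-material fraction of 0.139, with target at 0.371. This is my own reckoning, and it gives an estimated ceiling on the height, not a time. The reading at 0.500 h already lies below both lines, so expect the peak under that height.

The forecast gives 0.32 h and 30.5%, on the ground that “The peak occurs where formation equals loss”. Its height lies under my estimated ceiling.

The asked flask peaks at 0.386 h with 30.6%: the height agrees with the forecast, and the time stands later.

    starting material + partner ⇌ target (K = 4.10 M⁻¹, k = 0.0854 M⁻¹ min⁻¹)
    starting material + partner ⇌ isomer of the product (K = 13.0 M⁻¹, k = 0.00355 M⁻¹ min⁻¹)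
    target + catalyst ⇌ isomer of the product + catalyst, rate k3*[catalyst]*[target] forward; the back reaction follows from the equilibrium constant (k = 11.7 M⁻¹ min⁻¹)
    starting material + protic impurity → quenched substrate (k = 0.151 M⁻¹ min⁻¹)

At that peak starting material in the asked flask is 19.7% of the charge, above the crossing, and the ratio is 1.55, below the hold ratio of 2.67. At 12.0 h the hold ratio times the 1.03% of starting material left gives 0.0275 of target, and the asked flask holds 2.67%. With catalyst cut to 0.025 mol%, the neighbour's 0.909% of starting material gives 0.0242, and that neighbour holds 2.28%.

(The numbers in the tables are calculated with constants of no real substance; noise was put on by code.)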